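**Retrosynthetic overview**
1. The malonic half ester goes on last, by heating the primary allylic alcohol with Meldrum's acid. The exocyclic C=CH2 and the adjacent C–H stereocentre are created together by an enantioselective Pd/formate SN2'-type hydrogenolysis of a tetrasubstituted cyclohexenylmethyl carbonate.
2. The C10 side chain comes from geraniol, oxidised at its (E)-methyl group and homologated to a terminal diene. Hydroboration and B-alkyl Suzuki coupling with a ring enol triflate join it to the ring carbon that becomes the stereocentre.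
3. The only ring, the cyclohexane, is made first in one [3+3] operation. The dianion of methyl 4-methyl-3-oxopentanoate is alkylated twice by 1-bromo-3-chloropropane, at the isopropyl carbon (future C(CH3)2) and at the α-carbon (future C=CH2 carbon).
4. Enabling feature: in the cyclohexane the C(=CH2) carbon and the C(CH3)2 carbon are 1,3-related through the stereogenic CH, and the other three ring atoms are a bare CH2CH2CH2 bridge. Raising the CH to C=O and the =CH2 carbon to CO2CH3 makes the two flanking carbons the α- and γ-carbons of a β-keto ester. Both groups are used again, the C=O as coupling handle and the CO2CH3 as the methylene carbon.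

Key step: step 1

Assumption: (R)-MOP-phen is taken to deliver hydride to the face that gives the (S)-centre, by analogy with (E)-3,3-disubstituted allylic carbonates (the ring C(CH3)2 carbon plays the group trans to CH2O). The antipodal ligand would be used if a pilot run shows the opposite sense.

Step 1
Reactants: 1 methyl 4-methyl-3-oxopentanoate; 2 1-bromo-3-chloropropane
Product: 6 methyl 3,3-dimethyl-2-oxocyclohexane-1-carboxylate (racemic), via sodium lithium dianion 3 (not isolated), via chloro keto ester enolate 4 (not isolated), via iodo keto ester enolate 5 (not isolated)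
Conditions: NaH, THF, 0 °C; n-BuLi, 0 °C; 2, 0 °C to rt; then NaI (cat.), DMPU, 65 °C
Reagents that add atoms: none
Why: NaH removes the acidic α-proton and n-BuLi then the γ-methine proton, and the resulting 1,3-dianion reacts first at its more basic, fully substituted γ-carbon with the C–Br end of 2 (SN2), which creates the quaternary C(CH3)2 carbon and leaves the stabilised keto ester enolate untouched. After catalytic Finkelstein exchange that enolate closes on the remaining primary halide through carbon, so that both ring bonds come from one three-carbon reagent in one flask. The closest known reaction type is the γ-alkylation of β-keto ester dianions followed by cycloalkylation of the resulting ω-halo keto ester. The only ring is closed in the 6-(enolendo)-exo-tet mode, which the Baldwin rules for enolates allow and which the gem-dimethyl group should accelerate (Thorpe–Ingold effect). The one new stereocentre, the ester-bearing carbon, is not controlled and need not be, since it is enolisable and becomes sp2 in step 2. The step needs γ before α, Br before Cl and C- before O-alkylation: the first follows from the reactivity order of the dianion, the second from the leaving groups, and the third should be favoured by the chelated Li/Na enolate in THF and the soft iodide, while a second γ-alkylation is impossible at the now quaternary carbon.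

Step 2
Reactants: 6 methyl 3,3-dimethyl-2-oxocyclohexane-1-carboxylate
Product: 7 methyl 3,3-dimethyl-2-(trifluoromethylsulfonyloxy)cyclohex-1-ene-1-carboxylate
Conditions: NaH, Et2O, 0 °C; Tf2O, 0 °C
Reagents that add atoms: trifluoromethanesulfonic anhydride, O=S(=O)(OS(=O)(=O)C(F)(F)F)C(F)(F)F
Why: Enol triflate formation by O-sulfonylation of the sodium enolate should give a single vinyl triflate, because the other α-carbon is quaternary, and it erases the labile stereocentre of 6.

Step 3
Reactants: 8 geraniol
Product: 9 geranyl tert-butyldimethylsilyl ether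
Conditions: TBSCl, imidazole, DMF, rt
Reagents that add atoms: tert-butyldimethylsilyl chloride, CC(C)(C)[Si](C)(C)Cl
Why: Standard silylation of a primary alcohol masks the allylic hydroxyl through the hydride, palladium and organoborane steps that follow.

Step 4
Reactants: 9 geranyl tert-butyldimethylsilyl ether
Product: 10 (2E,6E)-8-(tert-butyldimethylsilyloxy)-2,6-dimethylocta-2,6-dien-1-ol
Conditions: SeO2 (cat.), t-BuOOH, CH2Cl2, 0 °C to rt
Reagents that add atoms: tert-butyl hydroperoxide, CC(C)(C)OO
Why: Selenium dioxide allylic oxidation (ene reaction, then [2,3]-sigmatropic shift) should attack the more electron-rich terminal trisubstituted alkene and give the (E)-allylic alcohol, with no stereocentre formed.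

Step 5
Reactants: 10 (2E,6E)-8-(tert-butyldimethylsilyloxy)-2,6-dimethylocta-2,6-dien-1-ol
Product: 11 (2E,6E)-8-(tert-butyldimethylsilyloxy)-2,6-dimethylocta-2,6-dienal
Conditions: MnO2, CH2Cl2, rt
Reagents that add atoms: none
Why: Manganese dioxide oxidation is selective for allylic alcohols and should stop at the enal without touching alkene geometry or the silyl ether.

Step 6
Reactants: 11 (2E,6E)-8-(tert-butyldimethylsilyloxy)-2,6-dimethylocta-2,6-dienal
Product: 12 tert-butyl{[(2E,6E)-3,7-dimethylnona-2,6,8-trien-1-yl]oxy}dimethylsilane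
Conditions: Ph3PCH3Br, n-BuLi, THF, 0 °C; then 11, −78 °C to rt
Reagents that add atoms: methyltriphenylphosphonium bromide, C[P+](c1ccccc1)(c1ccccc1)c1ccccc1.[Br-]
Why: Wittig methylenation of the enal adds the one missing chain carbon as a terminal vinyl group and leaves the (E)-trisubstituted alkenes unchanged.

Step 7
Reactants: 12 tert-butyl{[(2E,6E)-3,7-dimethylnona-2,6,8-trien-1-yl]oxy}dimethylsilane; 7 methyl 3,3-dimethyl-2-(trifluoromethylsulfonyloxy)cyclohex-1-ene-1-carboxylate
Product: 14 methyl 2-[(3E,7E)-9-(tert-butyldimethylsilyloxy)-3,7-dimethylnona-3,7-dien-1-yl]-3,3-dimethylcyclohex-1-ene-1-carboxylate, via B-alkyl-9-BBN 13 (not isolated)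
Conditions: 9-BBN-H, THF, 0 °C to rt; then 7, PdCl2(dppf) (cat.), AsPh3 (cat.), Cs2CO3, DMF/H2O, 50 °C
Reagents that add atoms: none
Why: 9-BBN-H should hydroborate only the monosubstituted alkene at its terminal carbon, and the B-alkyl Suzuki–Miyaura coupling then joins that carbon to the ester-activated vinyl triflate, a coupling type that tolerates a neighbouring gem-dimethyl carbon in trimethylcyclohexenyl triflates.

Step 8
Reactants: 14 methyl 2-[(3E,7E)-9-(tert-butyldimethylsilyloxy)-3,7-dimethylnona-3,7-dien-1-yl]-3,3-dimethylcyclohex-1-ene-1-carboxylate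
Product: 15 {2-[(3E,7E)-9-(tert-butyldimethylsilyloxy)-3,7-dimethylnona-3,7-dien-1-yl]-3,3-dimethylcyclohex-1-en-1-yl}methanol
Conditions: i-Bu2AlH, CH2Cl2, −78 °C
Reagents that add atoms: none
Why: 1,2-Reduction of the conjugated ester with i-Bu2AlH gives the primary allylic alcohol without conjugate reduction or loss of the silyl ether.

Step 9
Reactants: 15 {2-[(3E,7E)-9-(tert-butyldimethylsilyloxy)-3,7-dimethylnona-3,7-dien-1-yl]-3,3-dimethylcyclohex-1-en-1-yl}methanol
Product: 16 {2-[(3E,7E)-9-(tert-butyldimethylsilyloxy)-3,7-dimethylnona-3,7-dien-1-yl]-3,3-dimethylcyclohex-1-en-1-yl}methyl methyl carbonate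
Conditions: ClCO2Me, pyridine, CH2Cl2, 0 °C
Reagents that add atoms: methyl chloroformate, COC(=O)Cl
Why: Acylation of the only free hydroxyl gives the allylic carbonate, the one allylic C–O bond in the molecule that zerovalent palladium can ionise.

Step 10
Reactants: 16 {2-[(3E,7E)-9-(tert-butyldimethylsilyloxy)-3,7-dimethylnona-3,7-dien-1-yl]-3,3-dimethylcyclohex-1-en-1-yl}methyl methyl carbonate
Product: 17 tert-butyl({(2E,6E)-9-[(1S)-2,2-dimethyl-6-methylidenecyclohexyl]-3,7-dimethylnona-2,6-dien-1-yl}oxy)dimethylsilane
Conditions: Pd2(dba)3·CHCl3 (cat.), (R)-MOP-phen (cat.), HCO2H, 1,8-bis(dimethylamino)naphthalene, dioxane, 20 °C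
Reagents that add atoms: none
Why: In this asymmetric palladium-catalysed formate hydrogenolysis of an allylic carbonate (Tsuji-type allylic reduction), ionisation gives the π-allyl complex, the monodentate phosphine leaves a site for formate, and the Pd–H formed on CO2 loss is delivered to the more substituted allyl terminus, so the exocyclic alkene and the (S)-C–H stereocentre form together with the face chosen by the chiral ligand.

Step 11
Reactants: 17 tert-butyl({(2E,6E)-9-[(1S)-2,2-dimethyl-6-methylidenecyclohexyl]-3,7-dimethylnona-2,6-dien-1-yl}oxy)dimethylsilane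
Product: 18 (2E,6E)-9-[(1S)-2,2-dimethyl-6-methylidenecyclohexyl]-3,7-dimethylnona-2,6-dien-1-ol
Conditions: Bu4NF, THF, 0 °C to rt
Reagents that add atoms: none
Why: Fluoride desilylation is neutral enough to leave the exocyclic alkene, the stereocentre and the (E)-alkenes in place.

Step 12
Reactants: 18 (2E,6E)-9-[(1S)-2,2-dimethyl-6-methylidenecyclohexyl]-3,7-dimethylnona-2,6-dien-1-ol; 19 Meldrum's acid
Product: 20 3-({(2E,6E)-9-[(1S)-2,2-dimethyl-6-methylidenecyclohexyl]-3,7-dimethylnona-2,6-dien-1-yl}oxy)-3-oxopropanoic acid (target)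
Conditions: toluene, 90 °C
Reagents that add atoms: none
Why: Thermal ring-opening acylation of the alcohol by Meldrum's acid with loss of acetone gives the malonic half ester directly, without a strong acid or base that could move the exocyclic alkene.

**Compound list**
1 | methyl 4-methyl-3-oxopentanoate | CC(C)C(=O)CC(=O)OC | starting material
2 | 1-bromo-3-chloropropane | ClCCCBr | starting material
3 | sodium lithium 1-methoxy-4-methylpenta-1,3-diene-1,3-diolate (dianion of 1) | [Na+].[Li+].COC([O-])=CC([O-])=C(C)C | intermediate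
4 | sodium enolate of methyl 7-chloro-4,4-dimethyl-3-oxoheptanoate | [Na+].COC(=O)C=C([O-])C(C)(C)CCCCl | intermediate
5 | sodium enolate of methyl 7-iodo-4,4-dimethyl-3-oxoheptanoate | [Na+].COC(=O)C=C([O-])C(C)(C)CCCI | intermediate
6 | methyl 3,3-dimethyl-2-oxocyclohexane-1-carboxylate (racemic) | COC(=O)C1CCCC(C)(C)C1=O | intermediate
7 | methyl 3,3-dimethyl-2-(trifluoromethylsulfonyloxy)cyclohex-1-ene-1-carboxylate | COC(=O)C1=C(OS(=O)(=O)C(F)(F)F)C(C)(C)CCC1 | intermediate
8 | geraniol | CC(C)=CCC/C(C)=C/CO | starting material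
9 | geranyl tert-butyldimethylsilyl ether | CC(C)=CCC/C(C)=C/CO[Si](C)(C)C(C)(C)C | intermediate
10 | (2E,6E)-8-(tert-butyldimethylsilyloxy)-2,6-dimethylocta-2,6-dien-1-ol | OC/C(C)=C/CC/C(C)=C/CO[Si](C)(C)C(C)(C)C | intermediate
11 | (2E,6E)-8-(tert-butyldimethylsilyloxy)-2,6-dimethylocta-2,6-dienal | O=C/C(C)=C/CC/C(C)=C/CO[Si](C)(C)C(C)(C)C | intermediate
12 | tert-butyl{[(2E,6E)-3,7-dimethylnona-2,6,8-trien-1-yl]oxy}dimethylsilane | C=C/C(C)=C/CC/C(C)=C/CO[Si](C)(C)C(C)(C)C | intermediate
13 | 9-[(3E,7E)-9-(tert-butyldimethylsilyloxy)-3,7-dimethylnona-3,7-dien-1-yl]-9-borabicyclo[3.3.1]nonane | C(CB1C2CCCC1CCC2)/C(C)=C/CC/C(C)=C/CO[Si](C)(C)C(C)(C)C | intermediate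
14 | methyl 2-[(3E,7E)-9-(tert-butyldimethylsilyloxy)-3,7-dimethylnona-3,7-dien-1-yl]-3,3-dimethylcyclohex-1-ene-1-carboxylate | COC(=O)C1=C(CC/C(C)=C/CC/C(C)=C/CO[Si](C)(C)C(C)(C)C)C(C)(C)CCC1 | intermediate
15 | {2-[(3E,7E)-9-(tert-butyldimethylsilyloxy)-3,7-dimethylnona-3,7-dien-1-yl]-3,3-dimethylcyclohex-1-en-1-yl}methanol | OCC1=C(CC/C(C)=C/CC/C(C)=C/CO[Si](C)(C)C(C)(C)C)C(C)(C)CCC1 | intermediate
16 | {2-[(3E,7E)-9-(tert-butyldimethylsilyloxy)-3,7-dimethylnona-3,7-dien-1-yl]-3,3-dimethylcyclohex-1-en-1-yl}methyl methyl carbonate | COC(=O)OCC1=C(CC/C(C)=C/CC/C(C)=C/CO[Si](C)(C)C(C)(C)C)C(C)(C)CCC1 | intermediate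
17 | tert-butyl({(2E,6E)-9-[(1S)-2,2-dimethyl-6-methylidenecyclohexyl]-3,7-dimethylnona-2,6-dien-1-yl}oxy)dimethylsilane | C=C1CCCC(C)(C)[C@@H]1CC/C(C)=C/CC/C(C)=C/CO[Si](C)(C)C(C)(C)C | intermediate
18 | (2E,6E)-9-[(1S)-2,2-dimethyl-6-methylidenecyclohexyl]-3,7-dimethylnona-2,6-dien-1-ol | C=C1CCCC(C)(C)[C@@H]1CC/C(C)=C/CC/C(C)=C/CO | intermediate
19 | Meldrum's acid (2,2-dimethyl-1,3-dioxane-4,6-dione) | CC1(C)OC(=O)CC(=O)O1 | starting material
20 | 3-({(2E,6E)-9-[(1S)-2,2-dimethyl-6-methylidenecyclohexyl]-3,7-dimethylnona-2,6-dien-1-yl}oxy)-3-oxopropanoic acid | C=C1CCCC(C)(C)[C@@H]1CC/C(C)=C/CC/C(C)=C/COC(=O)CC(=O)O | target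

Total step count: 12. Longest linear sequence: 10 steps (steps 3 to 12, from geraniol).

**Steps most likely to fail**

Step 1. Deprotonation of the hindered methine may stay incomplete, the dianion may act as a base on the dihalide, or the last closure may go through the enolate oxygen. The fallback closes the ring by acylation instead of alkylation, setting out from 2. The lithium enolate of methyl isobutyrate (LiN(i-Pr)2, THF, −78 °C) is alkylated at the C–Br end of 2 to give methyl 5-chloro-2,2-dimethylpentanoate F1. Its chloride (NaI cat., DMPU) alkylates the lithium enolate of methyl acetate to give dimethyl 2,2-dimethylheptanedioate F2. A Dieckmann condensation (KOt-Bu, toluene), which can enolise only at the unsubstituted α-carbon, comes back to the route at 6.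

Step 7. Transmetalation and reductive elimination at a vinyl carbon flanked by a quaternary carbon may be slow, so triflate hydrolysis and protodeboronation could take over. The fallback replaces cross-coupling by conjugate addition–elimination and sets out from 13 and 6.
- Borane 13 is oxidised (H2O2, NaOH) to (3E,7E)-9-(tert-butyldimethylsilyloxy)-3,7-dimethylnona-3,7-dien-1-ol F3.
- F3 is converted (CBr4, PPh3) into the bromide F4, and F4 with Mg into the Grignard reagent F5.
- Keto ester 6 gives the enol diethyl phosphate F6 with NaH and ClP(O)(OEt)2.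
- Transmetalation of F5 with CuI gives the alkylcopper reagent F7, which adds to the β-carbon of F6 and expels phosphate, coming back at 14.

Step 10. Facial selectivity at the crowded π-allyl terminus may be poor, hydride may go to the primary terminus, or β-hydride loss may give dienes. The fallback sets the stereocentre by C–C instead of C–H bond formation and sets out from 7.
- Reductive detriflation of 7 (Pd(OAc)2, PPh3, HCO2H, Bu3N, DMF) gives methyl 3,3-dimethylcyclohex-1-ene-1-carboxylate F8.
- i-Bu2AlH gives (3,3-dimethylcyclohex-1-en-1-yl)methanol F9.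
- MsCl/LiCl gives 1-(chloromethyl)-3,3-dimethylcyclohex-1-ene F10.
- A copper-catalysed asymmetric allylic alkylation of F10 with the Grignard reagent F5 follows (Cu(O2CC4H3S) cat., chiral phosphoramidite, CH2Cl2, −78 °C), a reaction type known for 1-(chloromethyl)cycloalkenes. It attacks the ring =CH carbon in the SN2' sense and forms the side-chain bond, the exocyclic methylene and the stereocentre at once, coming back at 17.

**Further compounds**
F1 | step 1 | methyl 5-chloro-2,2-dimethylpentanoate | COC(=O)C(C)(C)CCCCl
F2 | step 1 | dimethyl 2,2-dimethylheptanedioate | COC(=O)C(C)(C)CCCCC(=O)OC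
F3 | step 7 | (3E,7E)-9-(tert-butyldimethylsilyloxy)-3,7-dimethylnona-3,7-dien-1-ol | OCC/C(C)=C/CC/C(C)=C/CO[Si](C)(C)C(C)(C)C
F4 | step 7 | {[(2E,6E)-9-bromo-3,7-dimethylnona-2,6-dien-1-yl]oxy}(tert-butyl)dimethylsilane | BrCC/C(C)=C/CC/C(C)=C/CO[Si](C)(C)C(C)(C)C
F5 | step 7 | (3E,7E)-9-(tert-butyldimethylsilyloxy)-3,7-dimethylnona-3,7-dien-1-ylmagnesium bromide | Br[Mg]CC/C(C)=C/CC/C(C)=C/CO[Si](C)(C)C(C)(C)C
F6 | step 7 | methyl 2-(diethoxyphosphoryloxy)-3,3-dimethylcyclohex-1-ene-1-carboxylate | CCOP(=O)(OCC)OC1=C(C(=O)OC)CCCC1(C)C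
F7 | step 7 | (3E,7E)-9-(tert-butyldimethylsilyloxy)-3,7-dimethylnona-3,7-dien-1-ylcopper | [Cu]CC/C(C)=C/CC/C(C)=C/CO[Si](C)(C)C(C)(C)C
F8 | step 10 | methyl 3,3-dimethylcyclohex-1-ene-1-carboxylate | COC(=O)C1=CC(C)(C)CCC1
F9 | step 10 | (3,3-dimethylcyclohex-1-en-1-yl)methanol | OCC1=CC(C)(C)CCC1
F10 | step 10 | 1-(chloromethyl)-3,3-dimethylcyclohex-1-ene | ClCC1=CC(C)(C)CCC1
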